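The seven-membered ring is disconnected at C4–C3a and C6–C7 (azulene locants). C4 (CMe2) sits next to ring-fusion carbon C3a and C8 (=CH2) next to C8a, which is the pattern left when a 2-methylpropenyl carbenoid adds to a 2-siloxydiene built on the cyclopentene. In one operation, carbenoid cyclopropanation of the enol ether alkene and Cope rearrangement of the cis-divinylcyclopropane close the cycloheptadiene, form both bonds, set C3a and leave C8 as a masked ketone. The precursor is cyclopentene 11, with the S quaternary carbon (methyl, CH2CO2tBu) beside a 1-(silyloxy)vinyl group. A chiral catalyst, not the remote quaternary centre, is relied on for the facial choice.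

Key step: step 9

Remark: azulene locants are used for all bicyclic compounds (C1 quaternary carbon, C3a/C8a ring fusion, C4 = CMe2, C6 = carbenoid-derived carbon, C8 = masked carbonyl carbon), and the ligand of step 2 and the catalyst of step 9 are assumed to induce in the sense shown by their closest analogues.

Step 1
Reactants: 1 diallyl adipate
Product: 3 prop-2-enyl 1-methyl-2-oxocyclopentane-1-carboxylate (racemic), via sodium ketoester enolate 2 (not isolated)
Conditions: NaH (1.1 equiv), THF, 0 → 60 °C; then MeI, rt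
Reagents that add atoms: iodomethane, CI
Why: Dieckmann condensation gives the stabilised sodium enolate, which should be C-methylated in the same flask (enolate alkylation).

Step 2
Reactants: 3 prop-2-enyl 1-methyl-2-oxocyclopentane-1-carboxylate
Product: 4 (2S)-2-methyl-2-(prop-2-enyl)cyclopentan-1-one
Conditions: Pd2(dba)3 (2.5 mol %), (S)-t-BuPHOX [(S)-4-tert-butyl-2-(2-diphenylphosphinophenyl)-4,5-dihydrooxazole] (6 mol %), THF, 30 °C
Reagents that add atoms: none
Why: Decarboxylative asymmetric allylic alkylation (Tsuji–Trost type), in which loss of CO2 gives a palladium–PHOX enolate whose inner-sphere allylation sets the quaternary centre, the S ligand being expected to give the S ketone by analogy with the cyclohexanone series.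

Step 3
Reactants: 4 (2S)-2-methyl-2-(prop-2-enyl)cyclopentan-1-one
Product: 5 2-[(1S)-1-methyl-2-oxocyclopentyl]acetic acid
Conditions: RuCl3·H2O (3 mol %), NaIO4 (4.2 equiv), MeCN/EtOAc/H2O, rt
Reagents that add atoms: sodium periodate, [Na+].[O-]I(=O)(=O)=O; water, O
Why: Oxidative cleavage of the terminal alkene by catalytic ruthenium tetroxide (periodate as terminal oxidant) should take the allyl group to CH2CO2H without touching the quaternary centre.

Step 4
Reactants: 5 2-[(1S)-1-methyl-2-oxocyclopentyl]acetic acid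
Product: 6 tert-butyl 2-[(1S)-1-methyl-2-oxocyclopentyl]acetate
Conditions: tert-butyl 2,2,2-trichloroacetimidate (2 equiv), BF3·OEt2 (cat.), CH2Cl2/cyclohexane, rt
Reagents that add atoms: tert-butyl 2,2,2-trichloroacetimidate, CC(C)(C)OC(=N)C(Cl)(Cl)Cl
Why: Acid-catalysed O-alkylation of the acid by the imidate (tert-butyl cation transfer) gives the base-stable ester that must survive the saponification of step 11.

Step 5
Reactants: 6 tert-butyl 2-[(1S)-1-methyl-2-oxocyclopentyl]acetate
Product: 8 tert-butyl 2-[(1S)-1-methyl-2-(trifluoromethanesulfonyloxy)cyclopent-2-en-1-yl]acetate, via lithium ketone enolate 7 (not isolated)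
Conditions: LiN(iPr)2 (1.1 equiv), THF, −78 °C; then PhNTf2, −78 → 0 °C; aqueous work-up
Reagents that add atoms: N-phenylbis(trifluoromethanesulfonimide), O=S(=O)(N(c1ccccc1)S(=O)(=O)C(F)(F)F)C(F)(F)F
Why: Kinetic enolisation can only occur at the ketone CH2 (the other α-carbon is quaternary and the neopentyl ester CH2 is less acidic), and O-sulfonylation of the enolate gives the vinyl triflate.

Step 6
Reactants: 8 tert-butyl 2-[(1S)-1-methyl-2-(trifluoromethanesulfonyloxy)cyclopent-2-en-1-yl]acetate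
Product: 10 tert-butyl 2-[(1S)-2-acetyl-1-methylcyclopent-2-en-1-yl]acetate, via ethoxydiene 9 (not isolated)
Conditions: tributyl(1-ethoxyvinyl)stannane (1.3 equiv), Pd(PPh3)4 (5 mol %), LiCl (3 equiv), THF, 65 °C; then 1 M HCl, rt
Reagents that add atoms: tributyl(1-ethoxyvinyl)stannane, CCCC[Sn](CCCC)(CCCC)C(=C)OCC; water, O
Why: Stille coupling of the vinyl triflate with the acyl-anion equivalent, followed by mild hydrolysis of the enol ether, should install the acetyl group as a conjugated enone.

Step 7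
Reactants: 10 tert-butyl 2-[(1S)-2-acetyl-1-methylcyclopent-2-en-1-yl]acetate
Product: 11 tert-butyl 2-[(1S)-2-{1-[(tert-butyldimethylsilyl)oxy]ethenyl}-1-methylcyclopent-2-en-1-yl]acetate
Conditions: TBSOTf (1.2 equiv), Et3N (2 equiv), CH2Cl2, −78 → 0 °C
Reagents that add atoms: tert-butyldimethylsilyl trifluoromethanesulfonate, CC(C)(C)[Si](C)(C)OS(=O)(=O)C(F)(F)F
Why: Soft enolisation of the methyl ketone (silyl triflate and amine) gives the cross-conjugated 2-siloxydiene, the hindered tert-butyl ester not being enolised under these conditions.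

Step 8
Reactants: 12 methyl 4-methylpent-3-enoate
Product: 13 methyl 2-diazo-4-methylpent-3-enoate
Conditions: 4-acetamidobenzenesulfonyl azide (1.3 equiv), DBU (1.5 equiv), MeCN, 0 °C → rt; kept cold and used at once
Reagents that add atoms: 4-acetamidobenzenesulfonyl azide, CC(=O)Nc1ccc(cc1)S(=O)(=O)N=[N+]=[N-]
Why: Regitz diazo transfer to the α-carbon of the dienolate of the β,γ-unsaturated ester should give the vinyldiazoacetate.

Step 9
Reactants: 11 tert-butyl 2-[(1S)-2-{1-[(tert-butyldimethylsilyl)oxy]ethenyl}-1-methylcyclopent-2-en-1-yl]acetate; 13 methyl 2-diazo-4-methylpent-3-enoate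
Product: 15 methyl (1S,3aS)-1-(2-tert-butoxy-2-oxoethyl)-8-[(tert-butyldimethylsilyl)oxy]-1,4,4-trimethyl-1,2,3,3a,4,7-hexahydroazulene-6-carboxylate, via cis-divinylcyclopropane 14 (not isolated)
Conditions: Rh2(R-DOSP)4 [dirhodium tetrakis((R)-N-(4-dodecylbenzenesulfonyl)prolinate)] (2 mol %), hexanes, −20 °C → rt, slow addition of 13 (2 equiv); then toluene, 110 °C
Reagents that add atoms: none
Why: The rhodium carbenoid from 13 cyclopropanates the electron-rich terminal enol ether alkene of 11 (carbenoid carbon to the diene CH2) to give cis-divinylcyclopropane 14, and heating then drives a [3,3] shift through a boat transition state in which the ring bond between the carbenoid carbon and the siloxy carbon breaks as the CMe2 terminus bonds to the cyclopentene CH. The closest known reaction type is the tandem cyclopropanation/Cope rearrangement (formal [4+3] cycloaddition) of vinyldiazoacetates with 2-siloxydienes. The seven-membered ring is closed sigmatropically, by Cope rearrangement of a cis-1,2-divinylcyclopropane, not by a polar cyclisation. The one new stereocentre, C3a, follows stereospecifically from the enol ether enantioface that is cyclopropanated; that face is imposed by the chiral prolinate catalyst, whose usual sense of induction should lead to C4 cis to the C1 methyl, so the weak bias of the remote quaternary carbon is overridden and material from the minor enantiomer of 11 ends as a separable diastereomer. The step needs chemoselectivity for the 1,1-disubstituted enol ether over the trisubstituted ring alkene (secured by its electron richness and unhindered CH2 terminus) and a cis arrangement of the two alkenyl groups (the usual preference of donor/acceptor carbenoids, the trans isomer being able to equilibrate through the donor–acceptor cyclopropane on heating). The methyl group that is cis on the CMe2 terminus points into the boat and slows the shift, which is why the mixture is heated to 110 °C after carbenoid transfer.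

Step 10
Reactants: 15 methyl (1S,3aS)-1-(2-tert-butoxy-2-oxoethyl)-8-[(tert-butyldimethylsilyl)oxy]-1,4,4-trimethyl-1,2,3,3a,4,7-hexahydroazulene-6-carboxylate
Product: 16 methyl (1S,3aS,6RS)-1-(2-tert-butoxy-2-oxoethyl)-8-[(tert-butyldimethylsilyl)oxy]-1,4,4-trimethyl-1,2,3,3a,4,5,6,7-octahydroazulene-6-carboxylate
Conditions: H2 (3 atm), 10% Pd/C, EtOAc, rt
Reagents that add atoms: none
Why: Heterogeneous catalytic hydrogenation should reduce the conjugated trisubstituted alkene and leave the tetrasubstituted silyl enol ether, the new C6 centre being of no consequence because its carboxyl group is removed in step 12.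

Step 11
Reactants: 16 methyl (1S,3aS,6RS)-1-(2-tert-butoxy-2-oxoethyl)-8-[(tert-butyldimethylsilyl)oxy]-1,4,4-trimethyl-1,2,3,3a,4,5,6,7-octahydroazulene-6-carboxylate
Product: 18 (1S,3aR,6RS,8aR)-1-(2-tert-butoxy-2-oxoethyl)-1,4,4-trimethyl-8-oxodecahydroazulene-6-carboxylic acid, via lithium carboxylate 17 (not isolated)
Conditions: LiOH (5 equiv), THF/MeOH/H2O, rt → 40 °C; then 1 M HCl to pH 1, THF, 0 °C → rt
Reagents that add atoms: lithium hydroxide, [Li+].[OH-]
Why: Saponification of the methyl ester (the tert-butyl ester and the hindered silyl enol ether resist hydroxide) is followed by acid hydrolysis of the enol ether, in which C-protonation at C8a from the convex face (that of H-3a, opposite the C4 arm of the seven-membered ring) should give the cis-fused ketone without the ketone meeting base.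

Step 12
Reactants: 18 (1S,3aR,6RS,8aR)-1-(2-tert-butoxy-2-oxoethyl)-1,4,4-trimethyl-8-oxodecahydroazulene-6-carboxylic acid
Product: 20 tert-butyl 2-[(1S,3aR,8aR)-1,4,4-trimethyl-8-oxodecahydroazulen-1-yl]acetate, via thiohydroxamate ester 19 (not isolated)
Conditions: 1-hydroxypyridine-2(1H)-thione (1.2 equiv), DCC (1.2 equiv), DMAP (cat.), CH2Cl2, rt, dark; then t-BuSH (5 equiv), visible light, rt
Reagents that add atoms: none
Why: Barton reductive decarboxylation is used because the carboxyl group is 1,4 to the ketone and cannot leave as a β-keto acid, so it is removed by a radical chain in which the secondary C6 radical takes hydrogen from the thiol.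

Step 13
Reactants: 20 tert-butyl 2-[(1S,3aR,8aR)-1,4,4-trimethyl-8-oxodecahydroazulen-1-yl]acetate
Product: 21 tert-butyl 2-[(1S,3aR,8aS)-1,4,4-trimethyl-8-methylidenedecahydroazulen-1-yl]acetate
Conditions: Zn, CH2Br2, TiCl4 (reagent preformed in THF), CH2Cl2, 0 °C → rt; aqueous work-up
Reagents that add atoms: dibromomethane, BrCBr
Why: Takai–Lombardo methylenation with a non-basic titanium–zinc methylene reagent should convert the hindered ketone to the exocyclic alkene without enolisation, which fixes C8a and leaves the ester untouched.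

Step 14
Reactants: 21 tert-butyl 2-[(1S,3aR,8aS)-1,4,4-trimethyl-8-methylidenedecahydroazulen-1-yl]acetate; 22 furan-2(5H)-one
Product: 24 tert-butyl (2R)-2-[(3R)-5-oxooxolan-3-yl]-2-[(1R,3aR,8aS)-1,4,4-trimethyl-8-methylidenedecahydroazulen-1-yl]acetate, via lithium ester enolate 23 (not isolated)
Conditions: LiN(iPr)2 (1.1 equiv), THF, −78 °C; then 22 (1.3 equiv), −78 °C; AcOH quench at −78 °C
Reagents that add atoms: none
Why: Michael addition of the lithium ester enolate (O–Li trans to the bicyclic group) to the butenolide, through a synclinal lithium-bridged transition state with the enolate hydrogen over the lactone ring, the bicyclic group anti to the lactone α-carbon and approach anti to the C1–C8a bond, should give the (2R,3′R) pair of new centres.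

Step 15
Reactants: 24 tert-butyl (2R)-2-[(3R)-5-oxooxolan-3-yl]-2-[(1R,3aR,8aS)-1,4,4-trimethyl-8-methylidenedecahydroazulen-1-yl]acetate
Product: 26 (2R)-2-[(3R)-5-oxooxolan-3-yl]-2-[(1R,3aR,8aS)-1,4,4-trimethyl-8-methylidenedecahydroazulen-1-yl]acetic acid, via trimethylsilyl ester 25 (not isolated)
Conditions: TMSOTf (3 equiv), 2,6-lutidine (5 equiv), CH2Cl2, 0 °C → rt; then H2O/MeOH
Reagents that add atoms: none
Why: Silyl triflate-mediated cleavage of the tert-butyl ester (loss of isobutene) under buffered conditions should spare the acid-sensitive exocyclic alkene and the lactone, the silyl ester being hydrolysed on work-up.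

Step 16
Reactants: 26 (2R)-2-[(3R)-5-oxooxolan-3-yl]-2-[(1R,3aR,8aS)-1,4,4-trimethyl-8-methylidenedecahydroazulen-1-yl]acetic acid
Product: 28 (4R)-4-{(1R)-2-hydroxy-1-[(1R,3aR,8aS)-1,4,4-trimethyl-8-methylidenedecahydroazulen-1-yl]ethyl}oxolan-2-one, via acyl fluoride 27 (not isolated)
Conditions: cyanuric fluoride (1 equiv), pyridine (1 equiv), CH2Cl2, −10 °C → rt; then NaBH4 (2 equiv), MeOH, 0 °C
Reagents that add atoms: none
Why: Chemoselective borohydride reduction of the acid through its configurationally stable acyl fluoride should leave the γ-lactone and the alkene alone at 0 °C and not epimerise the α-centre.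

Step 17
Reactants: 28 (4R)-4-{(1R)-2-hydroxy-1-[(1R,3aR,8aS)-1,4,4-trimethyl-8-methylidenedecahydroazulen-1-yl]ethyl}oxolan-2-one
Product: 29 (2R)-2-[(3R)-5-oxooxolan-3-yl]-2-[(1R,3aR,8aS)-1,4,4-trimethyl-8-methylidenedecahydroazulen-1-yl]ethyl acetate (CNP0235949.1)
Conditions: Ac2O (2 equiv), pyridine, DMAP (cat.), CH2Cl2, 0 °C → rt
Reagents that add atoms: acetic anhydride, CC(=O)OC(C)=O
Why: DMAP-catalysed acetylation of the primary alcohol completes the target before the hydroxy lactone can translactonise.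

Compound list

1 | diallyl adipate | C=CCOC(=O)CCCCC(=O)OCC=C | starting material
2 | sodium 2-[(prop-2-enyloxy)carbonyl]cyclopent-1-en-1-olate | [Na+].[O-]C1=C(C(=O)OCC=C)CCC1 | intermediate
3 | prop-2-enyl 1-methyl-2-oxocyclopentane-1-carboxylate (racemic) | CC1(C(=O)OCC=C)CCCC1=O | intermediate
4 | (2S)-2-methyl-2-(prop-2-enyl)cyclopentan-1-one | O=C1CCC[C@@]1(C)CC=C | intermediate
5 | 2-[(1S)-1-methyl-2-oxocyclopentyl]acetic acid | O=C1CCC[C@@]1(C)CC(=O)O | intermediate
6 | tert-butyl 2-[(1S)-1-methyl-2-oxocyclopentyl]acetate | O=C1CCC[C@@]1(C)CC(=O)OC(C)(C)C | intermediate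
7 | lithium (5S)-5-(2-tert-butoxy-2-oxoethyl)-5-methylcyclopent-1-en-1-olate | [Li+].[O-]C1=CCC[C@@]1(C)CC(=O)OC(C)(C)C | intermediate
8 | tert-butyl 2-[(1S)-1-methyl-2-(trifluoromethanesulfonyloxy)cyclopent-2-en-1-yl]acetate | O=S(=O)(OC1=CCC[C@@]1(C)CC(=O)OC(C)(C)C)C(F)(F)F | intermediate
9 | tert-butyl 2-[(1S)-2-(1-ethoxyethenyl)-1-methylcyclopent-2-en-1-yl]acetate | CCOC(=C)C1=CCC[C@@]1(C)CC(=O)OC(C)(C)C | intermediate
10 | tert-butyl 2-[(1S)-2-acetyl-1-methylcyclopent-2-en-1-yl]acetate | CC(=O)C1=CCC[C@@]1(C)CC(=O)OC(C)(C)C | intermediate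
11 | tert-butyl 2-[(1S)-2-{1-[(tert-butyldimethylsilyl)oxy]ethenyl}-1-methylcyclopent-2-en-1-yl]acetate | CC(C)(C)[Si](C)(C)OC(=C)C1=CCC[C@@]1(C)CC(=O)OC(C)(C)C | intermediate
12 | methyl 4-methylpent-3-enoate | COC(=O)CC=C(C)C | starting material
13 | methyl 2-diazo-4-methylpent-3-enoate | COC(=O)C(=[N+]=[N-])C=C(C)C | intermediate
14 | methyl (1R,2S)-2-[(5S)-5-(2-tert-butoxy-2-oxoethyl)-5-methylcyclopent-1-en-1-yl]-2-[(tert-butyldimethylsilyl)oxy]-1-(2-methylprop-1-enyl)cyclopropane-1-carboxylate (alkenyl and cyclopentenyl groups cis) | COC(=O)[C@@]1(C=C(C)C)C[C@]1(O[Si](C)(C)C(C)(C)C)C2=CCC[C@@]2(C)CC(=O)OC(C)(C)C | intermediate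
15 | methyl (1S,3aS)-1-(2-tert-butoxy-2-oxoethyl)-8-[(tert-butyldimethylsilyl)oxy]-1,4,4-trimethyl-1,2,3,3a,4,7-hexahydroazulene-6-carboxylate | CC(C)(C)[Si](C)(C)OC1=C2[C@](C)(CC(=O)OC(C)(C)C)CC[C@H]2C(C)(C)C=C(C(=O)OC)C1 | intermediate
16 | methyl (1S,3aS,6RS)-1-(2-tert-butoxy-2-oxoethyl)-8-[(tert-butyldimethylsilyl)oxy]-1,4,4-trimethyl-1,2,3,3a,4,5,6,7-octahydroazulene-6-carboxylate | CC(C)(C)[Si](C)(C)OC1=C2[C@](C)(CC(=O)OC(C)(C)C)CC[C@H]2C(C)(C)CC(C(=O)OC)C1 | intermediate
17 | lithium (1S,3aS,6RS)-1-(2-tert-butoxy-2-oxoethyl)-8-[(tert-butyldimethylsilyl)oxy]-1,4,4-trimethyl-1,2,3,3a,4,5,6,7-octahydroazulene-6-carboxylate | CC(C)(C)[Si](C)(C)OC1=C2[C@](C)(CC(=O)OC(C)(C)C)CC[C@H]2C(C)(C)CC(C(=O)[O-])C1.[Li+] | intermediate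
18 | (1S,3aR,6RS,8aR)-1-(2-tert-butoxy-2-oxoethyl)-1,4,4-trimethyl-8-oxodecahydroazulene-6-carboxylic acid (cis ring fusion) | O=C1CC(C(=O)O)CC(C)(C)[C@@H]2CC[C@@](C)(CC(=O)OC(C)(C)C)[C@H]12 | intermediate
19 | 2-sulfanylidenepyridin-1(2H)-yl (1S,3aR,6RS,8aR)-1-(2-tert-butoxy-2-oxoethyl)-1,4,4-trimethyl-8-oxodecahydroazulene-6-carboxylate | O=C1CC(C(=O)ON3C=CC=CC3=S)CC(C)(C)[C@@H]2CC[C@@](C)(CC(=O)OC(C)(C)C)[C@H]12 | intermediate
20 | tert-butyl 2-[(1S,3aR,8aR)-1,4,4-trimethyl-8-oxodecahydroazulen-1-yl]acetate | O=C1CCCC(C)(C)[C@@H]2CC[C@@](C)(CC(=O)OC(C)(C)C)[C@H]12 | intermediate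
21 | tert-butyl 2-[(1S,3aR,8aS)-1,4,4-trimethyl-8-methylidenedecahydroazulen-1-yl]acetate | C=C1CCCC(C)(C)[C@@H]2CC[C@@](C)(CC(=O)OC(C)(C)C)[C@H]12 | intermediate
22 | furan-2(5H)-one | O=C1OCC=C1 | starting material
23 | lithium enolate of 21 (O–Li trans to the bicyclic group) | C=C1CCCC(C)(C)[C@@H]2CC[C@@](C)(/C=C(/[O-])OC(C)(C)C)[C@H]12.[Li+] | intermediate
24 | tert-butyl (2R)-2-[(3R)-5-oxooxolan-3-yl]-2-[(1R,3aR,8aS)-1,4,4-trimethyl-8-methylidenedecahydroazulen-1-yl]acetate | C=C1CCCC(C)(C)[C@@H]2CC[C@@](C)([C@H](C(=O)OC(C)(C)C)[C@@H]3COC(=O)C3)[C@H]12 | intermediate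
25 | trimethylsilyl (2R)-2-[(3R)-5-oxooxolan-3-yl]-2-[(1R,3aR,8aS)-1,4,4-trimethyl-8-methylidenedecahydroazulen-1-yl]acetate | C=C1CCCC(C)(C)[C@@H]2CC[C@@](C)([C@H](C(=O)O[Si](C)(C)C)[C@@H]3COC(=O)C3)[C@H]12 | intermediate
26 | (2R)-2-[(3R)-5-oxooxolan-3-yl]-2-[(1R,3aR,8aS)-1,4,4-trimethyl-8-methylidenedecahydroazulen-1-yl]acetic acid | C=C1CCCC(C)(C)[C@@H]2CC[C@@](C)([C@H](C(=O)O)[C@@H]3COC(=O)C3)[C@H]12 | intermediate
27 | (2R)-2-[(3R)-5-oxooxolan-3-yl]-2-[(1R,3aR,8aS)-1,4,4-trimethyl-8-methylidenedecahydroazulen-1-yl]acetyl fluoride | C=C1CCCC(C)(C)[C@@H]2CC[C@@](C)([C@H](C(F)=O)[C@@H]3COC(=O)C3)[C@H]12 | intermediate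
28 | (4R)-4-{(1R)-2-hydroxy-1-[(1R,3aR,8aS)-1,4,4-trimethyl-8-methylidenedecahydroazulen-1-yl]ethyl}oxolan-2-one | C=C1CCCC(C)(C)[C@@H]2CC[C@@](C)([C@H](CO)[C@@H]3COC(=O)C3)[C@H]12 | intermediate
29 | (2R)-2-[(3R)-5-oxooxolan-3-yl]-2-[(1R,3aR,8aS)-1,4,4-trimethyl-8-methylidenedecahydroazulen-1-yl]ethyl acetate (CNP0235949.1) | C=C1CCCC(C)(C)[C@@H]2CC[C@@](C)([C@H](COC(C)=O)[C@@H]3COC(=O)C3)[C@H]12 | target

Total step count: 17. Longest linear sequence: 16 steps (steps 1–7 and 9–17); step 8 is a one-step side branch.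

Steps most likely to fail

Step 9. The carbenoid may be lost to 1,4-hydrogen shift or cyclopropene formation before it is trapped. The cis-methyl group may stall the Cope shift so that the donor–acceptor cyclopropane opens instead, or the wrong enol ether face may be cyclopropanated. The fallback sets out from 8 and returns at 20, and closes the seven-membered ring by conjugate addition and olefin metathesis. Aminocarbonylation of 8 (Pd(OAc)2, dppp, CO, MeNH(OMe)·HCl, Et3N, DMF, 60 °C) would give the N-methoxy-N-methylamide tert-butyl 2-[(1S)-2-[methoxy(methyl)carbamoyl]-1-methylcyclopent-2-en-1-yl]acetate F1. Allylmagnesium bromide (THF, −78 °C) would then give the allyl enone tert-butyl 2-[(1S)-2-(but-3-enoyl)-1-methylcyclopent-2-en-1-yl]acetate F2. Hosomi–Sakurai addition of trimethyl(3-methylbut-2-enyl)silane (TiCl4, CH2Cl2, −78 °C), which bonds through its γ-carbon, should deliver the CMe2–vinyl group to the ring β-carbon on the face anti to CH2CO2tBu and give tert-butyl 2-[(1S,2RS,3R)-2-(but-3-enoyl)-1-methyl-3-(2-methylbut-3-en-2-yl)cyclopentyl]acetate F3. Ring-closing metathesis (second-generation Grubbs catalyst, CH2Cl2, 40 °C) would give the cycloheptenone tert-butyl 2-[(1S,3aR,8aRS)-1,4,4-trimethyl-8-oxo-1,2,3,3a,4,7,8,8a-octahydroazulen-1-yl]acetate F4. Hydrogenation (H2, Pd/C, EtOAc) would lead to 20, its ring-fusion carbon then being settled by equilibration or by kinetic enolate protonation.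

Step 14. The hindered enolate may act as a base towards the butenolide (γ-deprotonation), and facial selection at the enolate carbon and at the butenolide β-carbon may be poor. The fallback sets out from 21 and returns at 24, and uses an enantiopure 5-alkoxybutenolide whose acetal centre dictates the acceptor face. Enolate 23 would be added to (5S)-5-[(1S,2R,5S)-menthyloxy]furan-2(5H)-one (THF, −78 °C), addition occurring trans to the menthyloxy group, to give tert-butyl (2R)-2-[(2S,3R)-2-{[(1S,2R,5S)-5-methyl-2-(propan-2-yl)cyclohexyl]oxy}-5-oxooxolan-3-yl]-2-[(1R,3aR,8aS)-1,4,4-trimethyl-8-methylidenedecahydroazulen-1-yl]acetate F5. NaBH4 with KOH in aqueous EtOH at 0 °C, then acidification, would reduce the acetal carbon through the ring-opened aldehyde and relactonise to 24.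

Step 11. C8a may be protonated from the concave face, or acid-catalysed enolisation may equilibrate the ketone, so that the trans-fused ring junction results. The fallback sets out from 16 and returns at 20; it postpones unmasking of the ketone and protonates a preformed enolate irreversibly at low temperature. Saponification of 16 (LiOH) with acidification only to pH 5 would give the enol ether acid (1S,3aS,6RS)-1-(2-tert-butoxy-2-oxoethyl)-8-[(tert-butyldimethylsilyl)oxy]-1,4,4-trimethyl-1,2,3,3a,4,5,6,7-octahydroazulene-6-carboxylic acid F6. Barton decarboxylation under the conditions of step 12 would give tert-butyl 2-[(1S,3aS)-8-[(tert-butyldimethylsilyl)oxy]-1,4,4-trimethyl-1,2,3,3a,4,5,6,7-octahydroazulen-1-yl]acetate F7. TASF (THF, −78 → −40 °C) would release the tris(dimethylamino)sulfonium enolate F8, which is quenched at −78 °C with 2,6-di-tert-butylphenol to give 20.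

Further compounds

F1 | step 9 | tert-butyl 2-[(1S)-2-[methoxy(methyl)carbamoyl]-1-methylcyclopent-2-en-1-yl]acetate | CON(C)C(=O)C1=CCC[C@@]1(C)CC(=O)OC(C)(C)C
F2 | step 9 | tert-butyl 2-[(1S)-2-(but-3-enoyl)-1-methylcyclopent-2-en-1-yl]acetate | C=CCC(=O)C1=CCC[C@@]1(C)CC(=O)OC(C)(C)C
F3 | step 9 | tert-butyl 2-[(1S,2RS,3R)-2-(but-3-enoyl)-1-methyl-3-(2-methylbut-3-en-2-yl)cyclopentyl]acetate | C=CC(C)(C)[C@@H]1CC[C@@](C)(CC(=O)OC(C)(C)C)C1C(=O)CC=C
F4 | step 9 | tert-butyl 2-[(1S,3aR,8aRS)-1,4,4-trimethyl-8-oxo-1,2,3,3a,4,7,8,8a-octahydroazulen-1-yl]acetate | O=C1CC=CC(C)(C)[C@@H]2CC[C@@](C)(CC(=O)OC(C)(C)C)C12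
F5 | step 14 | tert-butyl (2R)-2-[(2S,3R)-2-{[(1S,2R,5S)-5-methyl-2-(propan-2-yl)cyclohexyl]oxy}-5-oxooxolan-3-yl]-2-[(1R,3aR,8aS)-1,4,4-trimethyl-8-methylidenedecahydroazulen-1-yl]acetate | C=C1CCCC(C)(C)[C@@H]2CC[C@@](C)([C@H](C(=O)OC(C)(C)C)[C@@H]3[C@@H](O[C@H]4C[C@@H](C)CC[C@@H]4C(C)C)OC(=O)C3)[C@H]12
F6 | step 11 | (1S,3aS,6RS)-1-(2-tert-butoxy-2-oxoethyl)-8-[(tert-butyldimethylsilyl)oxy]-1,4,4-trimethyl-1,2,3,3a,4,5,6,7-octahydroazulene-6-carboxylic acid | CC(C)(C)[Si](C)(C)OC1=C2[C@](C)(CC(=O)OC(C)(C)C)CC[C@H]2C(C)(C)CC(C(=O)O)C1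
F7 | step 11 | tert-butyl 2-[(1S,3aS)-8-[(tert-butyldimethylsilyl)oxy]-1,4,4-trimethyl-1,2,3,3a,4,5,6,7-octahydroazulen-1-yl]acetate | CC(C)(C)[Si](C)(C)OC1=C2[C@](C)(CC(=O)OC(C)(C)C)CC[C@H]2C(C)(C)CCC1
F8 | step 11 | tris(dimethylamino)sulfonium (1S,3aS)-1-(2-tert-butoxy-2-oxoethyl)-1,4,4-trimethyl-1,2,3,3a,4,5,6,7-octahydroazulen-8-olate | CN(C)[S+](N(C)C)N(C)C.[O-]C1=C2[C@](C)(CC(=O)OC(C)(C)C)CC[C@H]2C(C)(C)CCC1
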